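**Retrosynthetic overview**
- Target 17 is cut at the bond between the bridge CH2 and ring A (the filicinic acid ring): aldehyde 13 and propionylfilicinic acid 15 (from flopropione 14) are joined by reductive Knoevenagel coupling, so the formyl carbon becomes the bridge.
- The strategy rests on the aryl ether bond O1–C8a of pyran ring C. O1 arrives on a side chain at C4a (Z C3=C4 alkene, C2 carbinol with the gem-dimethyl group), while aromatic ring B carries bromine at C8a and protected oxygens at C5 and C7 around the C6 formyl group. Palladium C–O coupling of 7 closes ring C to give 8.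
- Precursor 7 comes from the symmetric 4-bromo-2,6-dimethoxybenzaldehyde 1 by iodination next to bromine, exchange of OMe for OMOM, Sonogashira coupling with 5 and Z-selective semihydrogenation. Because 1 is symmetric, the bromide alone fixes where O1 ends up.
- After ring closure the C8 propanoyl group is installed by ring lithiation and Weinreb acylation (12), the MOM groups are removed (13), and the bridge is formed.
- Ring order: ring B is bought, ring C is closed in step 6, ring A is made separately in step 9 and attached last.

Key step: step 6

Remark on the chemistry: the target has no stereocentre and is drawn as the given enol tautomer; the methyl ethers of 1 are exchanged early for methoxymethyl ethers, because a late Lewis-acid cleavage of aryl methyl ethers would risk ionising the O1–C2 bond of the 2,2-dimethylchromene once a carbonyl group sits ortho to O1.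

**Step 1**
Reactants: 1 4-bromo-2,6-dimethoxybenzaldehyde
Product: 2 4-bromo-3-iodo-2,6-dimethoxybenzaldehyde
Conditions: NIS (1.05 equiv), TFA/MeCN, rt
Reagents that add atoms: N-iodosuccinimide, O=C1CCC(=O)N1I
Why: Electrophilic aromatic iodination; the two free ring positions of 1 are equivalent, each ortho to one methoxy, para to the other and meta to the formyl group, so one regioisomer should form and one equivalent of NIS should stop at the mono-iodide.

**Step 2**
Reactants: 2 4-bromo-3-iodo-2,6-dimethoxybenzaldehyde
Product: 3 4-bromo-2,6-dihydroxy-3-iodobenzaldehyde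
Conditions: BBr3 (3 equiv), CH2Cl2, –78 °C to rt; then H2O
Reagents that add atoms: none
Why: Lewis-acid ether cleavage (BBr3 demethylation) should free both phenols while the aldehyde and both aryl halides stay intact, and it is done here before any acid-sensitive group exists.

**Step 3**
Reactants: 3 4-bromo-2,6-dihydroxy-3-iodobenzaldehyde
Product: 4 4-bromo-3-iodo-2,6-bis(methoxymethoxy)benzaldehyde
Conditions: NaH (2.5 equiv), MOMCl (2.5 equiv), DMF, 0 °C to rt
Reagents that add atoms: chloromethyl methyl ether, COCCl
Why: Williamson-type O-alkylation of the bis-phenoxide (NaH is used so that the hydrogen-bonded phenol also reacts) gives acetal ethers that withstand the base, palladium and organolithium steps ahead and later come off under acid mild enough for the chromene.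

**Step 4**
Reactants: 4 4-bromo-3-iodo-2,6-bis(methoxymethoxy)benzaldehyde; 5 2-methylbut-3-yn-2-ol
Product: 6 4-bromo-3-(3-hydroxy-3-methylbut-1-yn-1-yl)-2,6-bis(methoxymethoxy)benzaldehyde
Conditions: PdCl2(PPh3)2 (cat.), CuI (cat.), Et3N, THF, rt
Reagents that add atoms: none
Why: Sonogashira coupling; oxidative addition into C–I is much faster than into C–Br at room temperature, so the bromide needed for ring closure is kept, and the protected ortho oxygen cannot cyclise onto the alkyne.

**Step 5**
Reactants: 6 4-bromo-3-(3-hydroxy-3-methylbut-1-yn-1-yl)-2,6-bis(methoxymethoxy)benzaldehyde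
Product: 7 4-bromo-3-[(Z)-3-hydroxy-3-methylbut-1-en-1-yl]-2,6-bis(methoxymethoxy)benzaldehyde
Conditions: H2 (1 atm), Pd/CaCO3 poisoned with Pb(OAc)2, quinoline, EtOAc, rt
Reagents that add atoms: none
Why: Lindlar semihydrogenation; syn delivery of hydrogen on the poisoned palladium surface should give the Z alkene and stop there, and the aryl bromide and the aldehyde are not expected to be reduced.

**Step 6**
Reactants: 7 4-bromo-3-[(Z)-3-hydroxy-3-methylbut-1-en-1-yl]-2,6-bis(methoxymethoxy)benzaldehyde
Product: 8 5,7-bis(methoxymethoxy)-2,2-dimethyl-2H-chromene-6-carbaldehyde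
Conditions: Pd(OAc)2 (5 mol %), 2-di-tert-butylphosphino-2',4',6'-triisopropylbiphenyl (10 mol %), Cs2CO3 (1.5 equiv), toluene, 80 °C
Reagents that add atoms: none
Why: Pd(OAc)2 is reduced in situ to a zerovalent palladium–phosphine complex that inserts into the C8a–Br bond (activated by the para formyl group), Cs2CO3 deprotonates the coordinated tertiary alcohol to give a seven-membered aryl(alkoxo) palladacycle of divalent palladium, and C–O reductive elimination forms O1–C8a and returns zerovalent palladium. The closest known reaction type is the palladium-catalysed intramolecular etherification of aryl bromides with tertiary alcohols (Buchwald–Hartwig-type C–O coupling). Ring C, the six-membered 2H-pyran, closes by this reductive elimination, in effect an intramolecular ipso substitution of bromide at C8a by the side-chain oxygen. No stereocentre is formed. The step needs C–O reductive elimination to outrun hydrodebromination and alkene isomerisation: the tertiary alkoxide has no carbinol hydrogen for β-hydride elimination, the Z alkene from step 5 holds the oxygen beside the bromide, and both the electron-poor aryl group and the bulky di-tert-butylbiarylphosphine speed reductive elimination. Regiochemistry is fixed because C8a carries the only halogen.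

**Step 7**
Reactants: 8 5,7-bis(methoxymethoxy)-2,2-dimethyl-2H-chromene-6-carbaldehyde
Product: 12 5,7-bis(methoxymethoxy)-2,2-dimethyl-8-propanoyl-2H-chromene-6-carbaldehyde, via lithium amino alkoxide 9 (not isolated), via ring-lithiated amino alkoxide 10 (not isolated), via Weinreb tetrahedral adduct 11 (not isolated)
Conditions: N-methylpiperazine, n-BuLi, THF, –20 °C, then 8; n-BuLi, TMEDA, –20 to 0 °C; EtC(O)N(OMe)Me, –78 °C to rt; aq. NH4Cl
Reagents that add atoms: N-methoxy-N-methylpropanamide, CCC(=O)N(C)OC
Why: In situ protection of the aldehyde as its lithium α-amino alkoxide, directed ortho-metalation at C8 (the only ring hydrogen, flanked by the C7 OMOM group and O1) and Weinreb ketone synthesis, whose chelated tetrahedral adduct stops at the ketone, should install the propanoyl group without any Lewis acid touching the chromene, and aqueous work-up releases both carbonyl groups.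

**Step 8**
Reactants: 12 5,7-bis(methoxymethoxy)-2,2-dimethyl-8-propanoyl-2H-chromene-6-carbaldehyde
Product: 13 5,7-dihydroxy-2,2-dimethyl-8-propanoyl-2H-chromene-6-carbaldehyde
Conditions: 3 M aq. HCl, MeOH, rt
Reagents that add atoms: none
Why: Acid-catalysed acetal cleavage (MOM removal with transfer of the CH2 unit to methanol) should free both phenols, each then hydrogen-bonded to a neighbouring carbonyl group, while the 2,2-dimethylchromene is expected to tolerate dilute protic acid at room temperature.

**Step 9**
Reactants: 14 flopropione (2,4,6-trihydroxypropiophenone)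
Product: 15 propionylfilicinic acid (3,5-dihydroxy-4,4-dimethyl-2-propanoylcyclohexa-2,5-dien-1-one)
Conditions: NaOMe (3 equiv), MeI (2.2 equiv), MeOH, 0 °C to rt
Reagents that add atoms: iodomethane, CI
Why: Base-mediated dearomative C-methylation of an acylphloroglucinol; two C-alkylations at the same ring carbon give the gem-dimethyl cyclohexadienone, the established entry to acylfilicinic acids, and the product should be separable from under- and over-methylated material by its acidity and by chromatography.

**Step 10**
Reactants: 13 5,7-dihydroxy-2,2-dimethyl-8-propanoyl-2H-chromene-6-carbaldehyde; 15 propionylfilicinic acid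
Product: 17 2-[(5,7-dihydroxy-2,2-dimethyl-8-propanoyl-2H-chromen-6-yl)methyl]-3,5-dihydroxy-4,4-dimethyl-6-propanoylcyclohexa-2,5-dien-1-one (target), via alkylidene triketone 16 (not isolated)
Conditions: L-proline (20 mol %), diethyl 2,6-dimethyl-1,4-dihydropyridine-3,5-dicarboxylate (Hantzsch ester, 1.2 equiv), CH2Cl2, rt
Reagents that add atoms: none
Why: Organocatalytic three-component reductive alkylation (Knoevenagel condensation followed by conjugate hydride transfer from the Hantzsch ester); proline activates the aldehyde as its iminium ion, the only nucleophilic ring CH of 15 condenses to the quinone-methide-like alkylidene 16, and the dihydropyridine should reduce 16 in the flask before a second molecule of 15 can add, so only the mixed dimer can form.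

**Compound list**
1 | 4-bromo-2,6-dimethoxybenzaldehyde | COc1cc(Br)cc(OC)c1C=O | starting material
2 | 4-bromo-3-iodo-2,6-dimethoxybenzaldehyde | COc1cc(Br)c(I)c(OC)c1C=O | intermediate
3 | 4-bromo-2,6-dihydroxy-3-iodobenzaldehyde | Oc1cc(Br)c(I)c(O)c1C=O | intermediate
4 | 4-bromo-3-iodo-2,6-bis(methoxymethoxy)benzaldehyde | COCOc1cc(Br)c(I)c(OCOC)c1C=O | intermediate
5 | 2-methylbut-3-yn-2-ol | CC(C)(O)C#C | starting material
6 | 4-bromo-3-(3-hydroxy-3-methylbut-1-yn-1-yl)-2,6-bis(methoxymethoxy)benzaldehyde | COCOc1cc(Br)c(C#CC(C)(C)O)c(OCOC)c1C=O | intermediate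
7 | 4-bromo-3-[(Z)-3-hydroxy-3-methylbut-1-en-1-yl]-2,6-bis(methoxymethoxy)benzaldehyde | COCOc1cc(Br)c(/C=C\C(C)(C)O)c(OCOC)c1C=O | intermediate
8 | 5,7-bis(methoxymethoxy)-2,2-dimethyl-2H-chromene-6-carbaldehyde | COCOc1cc2OC(C)(C)C=Cc2c(OCOC)c1C=O | intermediate
9 | lithium α-amino alkoxide of 8 with N-methylpiperazine (racemic at the carbinol carbon, not isolated) | COCOc1cc2OC(C)(C)C=Cc2c(OCOC)c1C(O[Li])N3CCN(C)CC3 | intermediate
10 | C8-lithiated amino alkoxide (not isolated) | COCOc1c([Li])c2OC(C)(C)C=Cc2c(OCOC)c1C(O[Li])N3CCN(C)CC3 | intermediate
11 | tetrahedral adduct of 10 with the Weinreb amide (not isolated) | COCOc1c(C(CC)(O[Li])N(C)OC)c2OC(C)(C)C=Cc2c(OCOC)c1C(O[Li])N3CCN(C)CC3 | intermediate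
12 | 5,7-bis(methoxymethoxy)-2,2-dimethyl-8-propanoyl-2H-chromene-6-carbaldehyde | COCOc1c(C(=O)CC)c2OC(C)(C)C=Cc2c(OCOC)c1C=O | intermediate
13 | 5,7-dihydroxy-2,2-dimethyl-8-propanoyl-2H-chromene-6-carbaldehyde | CCC(=O)c1c(O)c(C=O)c(O)c2C=CC(C)(C)Oc12 | intermediate
14 | flopropione (2,4,6-trihydroxypropiophenone) | CCC(=O)c1c(O)cc(O)cc1O | starting material
15 | propionylfilicinic acid (3,5-dihydroxy-4,4-dimethyl-2-propanoylcyclohexa-2,5-dien-1-one) | CCC(=O)C1=C(O)C(C)(C)C(O)=CC1=O | intermediate
16 | 2-[(5,7-dihydroxy-2,2-dimethyl-8-propanoyl-2H-chromen-6-yl)methylidene]-5-hydroxy-6,6-dimethyl-4-propanoylcyclohex-4-ene-1,3-dione (alkene geometry undefined, not isolated) | CCC(=O)C1=C(O)C(C)(C)C(=O)C(=Cc2c(O)c3C=CC(C)(C)Oc3c(C(=O)CC)c2O)C1=O | intermediate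
17 | 2-[(5,7-dihydroxy-2,2-dimethyl-8-propanoyl-2H-chromen-6-yl)methyl]-3,5-dihydroxy-4,4-dimethyl-6-propanoylcyclohexa-2,5-dien-1-one | CCC(=O)C1=C(O)C(C)(C)C(O)=C(Cc2c(O)c3c(c(C(=O)CC)c2O)OC(C)(C)C=C3)C1=O | target

**Step count**
Total steps: 10. Longest linear sequence: 9 (steps 1 to 8, then step 10); step 9 is a one-step side branch.

**Steps most likely to fail**

Step 7. The amino alkoxide may form incompletely at the hindered formyl group, so that butyllithium adds to the aldehyde, or ring lithiation may stall and return 8. The fallback replaces metalation by electrophilic substitution and sets out from 8. Removal of both MOM groups with HCl in MeOH would give 5,7-dihydroxy-2,2-dimethyl-2H-chromene-6-carbaldehyde F1. Its only free ring position, C8, is ortho to the C7 hydroxyl and para to the C5 hydroxyl. Friedel–Crafts C-acylation with propanoic anhydride and BF3·OEt2 in CH2Cl2 at 0 °C to rt, with mild aqueous hydrolysis of boron chelates and any phenyl ester, should then give 13, where the route is rejoined without step 8.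

Step 10. Condensation may be slow at the doubly hydrogen-bonded, flanked aldehyde, and a second molecule of 15 may add to 16 before hydride transfer. The fallback separates reduction from C–C bond formation and sets out from 13. Reductive amination with dimethylamine and NaBH(OAc)3 in 1,2-dichloroethane should give the phenolic Mannich base 1-[6-[(dimethylamino)methyl]-5,7-dihydroxy-2,2-dimethyl-2H-chromen-8-yl]propan-1-one F2. Heating F2 with 15 in toluene at about 90 °C should expel dimethylamine, and the resulting ortho-quinone methide should be trapped by the ring CH of 15, giving 17 directly.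

Step 6. Hydrodebromination may win if alkoxide binding or reductive elimination is slow, and a palladium hydride may isomerise the Z alkene to E, which moves the hydroxyl out of reach. The fallback closes ring C at the other C–O bond (C2–O1) and sets out from 7. Palladium-catalysed hydroxylation of the aryl bromide (Pd2(dba)3, the same phosphine, KOH, dioxane/water, 100 °C) should give 4-hydroxy-3-[(Z)-3-hydroxy-3-methylbut-1-en-1-yl]-2,6-bis(methoxymethoxy)benzaldehyde F3. Cyclodehydration with catalytic pyridinium p-toluenesulfonate in CH2Cl2 at rt, in which the new phenol captures the tertiary allylic cation, should then give 8. Only this phenol is free, so the regiochemistry stays defined.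

**Further compounds**
F1 | step 7 | 5,7-dihydroxy-2,2-dimethyl-2H-chromene-6-carbaldehyde | Oc1cc2OC(C)(C)C=Cc2c(O)c1C=O
F2 | step 10 | 1-[6-[(dimethylamino)methyl]-5,7-dihydroxy-2,2-dimethyl-2H-chromen-8-yl]propan-1-one | CCC(=O)c1c(O)c(CN(C)C)c(O)c2C=CC(C)(C)Oc12
F3 | step 6 | 4-hydroxy-3-[(Z)-3-hydroxy-3-methylbut-1-en-1-yl]-2,6-bis(methoxymethoxy)benzaldehyde | COCOc1cc(O)c(/C=C\C(C)(C)O)c(OCOC)c1C=O
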